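Core numbering used throughout: C1 is the quaternary carbon (methyl and the ethenyl arm), C2 and C3 are the methylenes, C4 is the methyl-bearing alkene carbon, C5 the alkene CH and C6 the CH that carries the coumarinyl group.

## Analysis of the target

The target 22 is a 1,4-dimethylcyclohexene core carrying two 5,7-dimethoxycoumarin units, both bonded through their C8. One sits directly on ring carbon C6; the other is joined to C1 through an (E)-ethenyl bridge. There are two adjacent stereocentres, the all-carbon quaternary C1 (R) and the tertiary C6 (R). The aryl group on C6 is cis to the ethenyl arm and trans to the C1 methyl group.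

The sensitive groups are the two coumarin lactones, which are opened by hydroxide or alkoxide, reduced by strong hydride donors and attacked at C4 by soft nucleophiles. The electron-rich arene rings are open to electrophiles. The C6–H bond is both benzylic and allylic, so acid or base can move the ring alkene or epimerise C6.

The difficulty is a quaternary stereocentre, as one enantiomer, directly beside a carbon bearing an aryl group with two ortho oxygen substituents, together with a ring alkene that must sit at C4=C5 and nowhere else.

The strategy rests on one feature. C5, C6, C1 and C2 form a 3,3-disubstituted cyclobutanone in disguise, with the carbonyl at C5, and this ring is prochiral as long as C2 and C6 are both CH2. C3–C4 with its methyl group is a two-carbon alkyne unit. Inserting that alkyne into one of the two acyl C–C bonds closes the six-membered ring and makes C1 stereogenic in the same step.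

## Retrosynthetic reasoning

**22 to 21 and 12.** The bond between the ethenyl carbon and C8 of the second coumarin is cut. This brings that coumarin in intact and late, and lets the E geometry come from a syn hydroboration. Forward, a Suzuki–Miyaura coupling must join an (E)-alkenylboronate to a di-ortho-substituted aryl bromide without opening either lactone.

**21 to 20.** The alkenylboronate is traced to a terminal alkyne on C1. Until this point the alkyne is a slim, rod-like stand-in for the ethenyl arm, which matters twice earlier: for differentiation from methyl in the key step, and for the configuration at C6.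

**20 to 17 to 16.** The C4=C5 alkene with a methylene at C3 is the product of a reductive 1,3-transposition of a C5 carbonyl conjugated to a C3=C4 alkene. The sulfonylhydrazone 17 of enone 16 is therefore the precursor. The gain is regiochemical certainty: the alkene can only end at C4=C5, and the oxygen that served the earlier chemistry leaves without trace.

**16 to 15.** The C3–H and the alkyne C–H are traced to C–Si bonds. The silicon on C3 is the regiocontrol element of the ring-forming step. It must leave while the enone is still in place: after the transposition it would be an allylsilane, and its removal would drag the alkene to C3=C4. A trialkylsilyl group on the β-carbon of an enone resists acid (ipso protonation falls on an electron-poor carbon). The silyl group is therefore chosen as benzyldimethylsilyl, which fluoride cleaves under mild conditions together with the alkyne silyl group.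

**15 to 10 and 12.** The C6–aryl bond is cut. C6 is the α′ carbon of the C5 ketone, so a palladium-catalysed enolate arylation with the same bromide 12 serves. C6 stays epimerisable next to the carbonyl, and equilibration should put the aryl group trans to the C1 methyl and next to the slim alkynyl group.

**10 to 6 and 9.** This is the key disconnection. The bonds C4–C5 and C2–C3 are cut, so the cyclohexenone becomes cyclobutanone 6 plus silylalkyne 9. Ring, two skeletal bonds and the C1 stereocentre come from one catalytic step, and both partners are simple and achiral. Forward, a chiral zerovalent nickel catalyst must choose one of two enantiotopic acyl C–C bonds and orient the alkyne so that methyl lands on C4.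

**6 to 5 to 2 and 4.** The cyclobutanone is opened to a (2+2) cycloaddition between the 1,1-disubstituted alkene of silyl enyne 2 and dichloroketene 4 (from 3), followed by reductive removal of both chlorine atoms. Enyne 2 is the C-silylation product of 1.

**Branches.** Alkyne 9 is the coupling product of 7 and 8. Bromide 12 comes from electrophilic bromination of coumarin 11.

## Alternatives that were turned down

**Alternative 1:** Both benzene rings of the coumarins are disconnected by a two-fold Danheiser benzannulation.
- *Key step.* The bis(siloxyalkyne) A2 of the finished core is heated with 3-methoxycyclobut-2-enone A3. The ketene formed on ring opening of A3 adds to each ynol ether; four-electron ring opening and six-electron closure then give the bis(resorcinol monosilyl ether) A1, forming C8–C8a, C6–C7 and C4a–C8a of each future coumarin.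
- *For.* No aryl–carbon bond has to be forced at a hindered position, and the substitution pattern at C8 is fixed by the mechanism. On both points this plan is stronger than the chosen one, which depends on a hindered enolate arylation and on regioselective bromination of 11.
- *Against.* The step does nothing for the real problem. The cyclohexene with both stereocentres has to be made first, as one enantiomer, carrying two fragile ynol ethers, one of them part of a conjugated enyne that offers the ketene other reaction modes. After the benzannulation each ring still needs lactone annulation at C4a, desilylation and O-methylation with two phenolic oxygens told apart, all done twice, to rebuild a ring system that 11 already contains.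
- *Comparison.* The chosen route is far shorter, uses 11 directly, and spends its one uncertain step on the quaternary stereocentre.

**Alternative 2:** The core bonds C1–C2 and C5–C6 are disconnected by a Diels–Alder reaction.
- *Key step.* The two carbon substituents of C1 are carried as a methyl ester and a lactone carbonyl tied to the C7 oxygen of the coumarin. The C3–C4 double bond of the angular pyranocoumarin carboxylate A5 adds the silyl diene A6 and gives the cis-fused adduct A4.
- *For.* The ring and both stereocentres form at once. The cis relation between the aryl group and the future ethenyl arm is guaranteed by the ring fusion, which is stronger than the equilibration used in the chosen route. Protodesilylation of the allylsilane in A4 would place the alkene at C4=C5 cleanly, and the chelating dienophile suits chiral Lewis acids.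
- *Against.* The dienophile double bond is trisubstituted, conjugated to a donor-rich arene and part of a pyranone. The diene must bond its silyl-bearing terminus to the hindered benzylic carbon. Low reactivity and uncertain absolute control are therefore expected. Afterwards three ester-type carbonyls must be told apart: one neopentyl carbonyl reduced all the way to methyl, the other turned into the E-alkene carrying the second coumarin, and the freed phenol methylated, all beside a hydride-sensitive coumarin.
- *Comparison.* The chosen route needs no redox work at neopentyl positions and reaches the target in fewer steps.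

**Alternative 3:** The benzene ring of the C6-bound coumarin is cut at its C5–C6 bond (coumarin numbering).
- *Key step.* The methyl ketone enolate of the pyranone ester A8 attacks the ester carbonyl in a Claisen closure and, after tautomerisation, gives the 5,7-dihydroxycoumarin nitrile A7.
- *For.* The bond from the core to the arene is made as an ordinary sp3–sp3 bond before the arene exists, and its position on the ring is unambiguous. Both points are stronger than the hindered arylation of the chosen route. The nitrile is a compact precursor of the ethenyl arm.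
- *Against.* A 2-pyranone is itself an electrophile towards enolates and bases. The most acidic proton of A8 is the methine between ketone and pyranone, so the reacting methyl enolate needs a dianion. Making A8 with both stereocentres is the unsolved part; the problem is moved, not solved. After the key step, methylation, nitrile reduction and an E-selective olefination with a second coumarin fragment remain.
- *Comparison.* The chosen route builds the quaternary centre catalytically from achiral fragments and attaches both coumarins from one bromide.

Key step: step 5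

Assumption: bromination of 11 with NBS is taken to occur mainly at C8 (para to the 5-methoxy group, flanked by one methoxy group and the ring oxygen); any 6- or 3-bromo isomer is removed at that stage by crystallisation or chromatography.

## Route

Step 1
Reactants: 1 2-methylbut-1-en-3-yne
Product: 2 triisopropyl(3-methylbut-3-en-1-yn-1-yl)silane
Conditions: n-BuLi, THF, −78 °C; i-Pr3SiOTf, −78 °C to rt
Reagents that add atoms: triisopropylsilyl trifluoromethanesulfonate, CC(C)[Si](OS(=O)(=O)C(F)(F)F)(C(C)C)C(C)C
Why: Deprotonation of the terminal alkyne and C-silylation of the lithium acetylide; the bulky silyl group shields this alkyne from ketene, nickel and palladium in the later steps.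

Step 2
Reactants: 2 triisopropyl(3-methylbut-3-en-1-yn-1-yl)silane; 3 trichloroacetyl chloride
Product: 5 racemic 2,2-dichloro-3-methyl-3-[(triisopropylsilyl)ethynyl]cyclobutan-1-one, via dichloroketene 4 (not isolated)
Conditions: Zn(Cu), POCl3, Et2O, reflux
Reagents that add atoms: none
Why: Dichloroketene, formed by zinc dechlorination of 3, adds to the 1,1-disubstituted alkene in a ketene (2+2) cycloaddition, the ketene carbonyl carbon bonding to the terminal CH2; the silyl-shielded alkyne should not compete.

Step 3
Reactants: 5 racemic 2,2-dichloro-3-methyl-3-[(triisopropylsilyl)ethynyl]cyclobutan-1-one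
Product: 6 3-methyl-3-[(triisopropylsilyl)ethynyl]cyclobutan-1-one
Conditions: Zn, AcOH, rt to 50 °C
Reagents that add atoms: none
Why: Zinc reduces both α C–Cl bonds through zinc enolates; the product has a mirror plane through C1 and C3 of the four-membered ring, so its two CH2–C(O) bonds are enantiotopic.

Step 4
Reactants: 7 prop-1-yn-1-ylmagnesium bromide; 8 benzylchlorodimethylsilane
Product: 9 benzyldimethyl(prop-1-yn-1-yl)silane
Conditions: THF, 0 °C to rt
Reagents that add atoms: none
Why: Substitution at silicon by the alkynyl Grignard reagent gives the silylalkyne whose silyl group later leaves with fluoride.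

Step 5
Reactants: 6 3-methyl-3-[(triisopropylsilyl)ethynyl]cyclobutan-1-one; 9 benzyldimethyl(prop-1-yn-1-yl)silane
Product: 10 (5R)-3-(benzyldimethylsilyl)-2,5-dimethyl-5-[(triisopropylsilyl)ethynyl]cyclohex-2-en-1-one
Conditions: Ni(cod)2 (10 mol%), chiral BINOL-derived N,N-bis(1-phenylethyl)phosphoramidite (20 mol%), 9 (2 equiv), toluene, 60–90 °C
Reagents that add atoms: none
Why: Proposed new method: zerovalent nickel bound to the chiral phosphoramidite couples the carbonyl group of 6 and the alkyne of 9 by oxidative cyclisation to a spiro oxanickelacyclopentene (divalent nickel), in which the methyl-bearing alkyne carbon is bonded to the former carbonyl carbon C5 and the silyl-bearing carbon C3 to nickel. β-Carbon elimination then cleaves one of the two enantiotopic C5–CH2 bonds of the strained ring to give a seven-membered nickelacycle, and C(sp3)–C(sp2) reductive elimination forms C2–C3 and releases 10. The closest known reaction type is the zerovalent-nickel-catalysed intermolecular insertion of internal alkynes into 3,3-disubstituted cyclobutanones with achiral phosphines, together with enantioselective intramolecular insertions into cyclobutanones under nickel–phosphoramidite catalysis; the intermolecular desymmetrisation has no direct precedent. The six-membered ring closes by reductive elimination from the seven-membered metallacycle, a formal (4+2) ring expansion in which C4–C5 and C2–C3 are the new bonds. No bond at C1 is made or broken; C1 becomes stereogenic because the ligand decides which CH2–C(O) bond undergoes β-carbon elimination, its pocket telling the methyl group from the long silylethynyl rod. The step needs alkyne regioselectivity, which the silyl group secures by taking the nickel-bound position in the oxidative cyclisation, so that methyl ends on C4 beside the carbonyl. It also needs chemoselectivity for 9 over the alkyne of 6, which the triisopropylsilyl group and the quaternary carbon secure by shielding. The ligand antipode that gives the (5R) product is chosen once the configuration of 10 has been assigned.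

Step 6
Reactants: 11 5,7-dimethoxy-2H-chromen-2-one (5,7-dimethoxycoumarin)
Product: 12 8-bromo-5,7-dimethoxy-2H-chromen-2-one
Conditions: NBS, MeCN, 0 °C to rt
Reagents that add atoms: N-bromosuccinimide, O=C1CCC(=O)N1Br
Why: Electrophilic aromatic bromination of the phloroglucinol-type ring; C8 is para to the 5-methoxy group and less crowded than C6, which lies between two methoxy groups.

Step 7
Reactants: 10 (5R)-3-(benzyldimethylsilyl)-2,5-dimethyl-5-[(triisopropylsilyl)ethynyl]cyclohex-2-en-1-one; 12 8-bromo-5,7-dimethoxy-2H-chromen-2-one
Product: 15 (5S,6R)-3-(benzyldimethylsilyl)-6-(5,7-dimethoxy-2-oxo-2H-chromen-8-yl)-2,5-dimethyl-5-[(triisopropylsilyl)ethynyl]cyclohex-2-en-1-one, via lithium enolate 13 (not isolated), via chlorozinc enolate 14 (not isolated)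
Conditions: LiN(i-Pr)2, THF, −78 °C; ZnCl2, −78 to 0 °C; 12, Pd(dba)2 (5 mol%), P(t-Bu)3 (10 mol%), THF, 50 °C; then DBU, MeCN, rt
Reagents that add atoms: none
Why: Kinetic deprotonation of the enone takes place at the α′ carbon C6, and the zinc enolate is coupled with the bromide by palladium-catalysed enolate arylation (Negishi type) without free strong base, which spares the lactone and the vinylsilane. C6 remains epimerisable, and base equilibration should place the aryl group trans to the C1 methyl (the two trans-diaxial on the half-chair) and gauche only to the slim alkynyl group. The descriptor at the quaternary carbon changes from R to S only because the CIP priorities change.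

Step 8
Reactants: 15 (5S,6R)-3-(benzyldimethylsilyl)-6-(5,7-dimethoxy-2-oxo-2H-chromen-8-yl)-2,5-dimethyl-5-[(triisopropylsilyl)ethynyl]cyclohex-2-en-1-one
Product: 16 (5S,6R)-6-(5,7-dimethoxy-2-oxo-2H-chromen-8-yl)-5-ethynyl-2,5-dimethylcyclohex-2-en-1-one
Conditions: Bu4NF, THF (wet), 0 °C to rt
Reagents that add atoms: none
Why: Fluoride cleaves the alkynyl C–Si bond and, through the fluoride-activated benzyldimethylsilyl group, the vinylic C–Si bond with retention of the alkene position (protodesilylation). C6 may equilibrate under these basic conditions but should stay in the same preferred configuration.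

Step 9
Reactants: 16 (5S,6R)-6-(5,7-dimethoxy-2-oxo-2H-chromen-8-yl)-5-ethynyl-2,5-dimethylcyclohex-2-en-1-one
Product: 17 N′-[(5S,6R)-6-(5,7-dimethoxy-2-oxo-2H-chromen-8-yl)-5-ethynyl-2,5-dimethylcyclohex-2-en-1-ylidene]-4-methylbenzenesulfonohydrazide (C=N geometry not defined)
Conditions: TsNHNH2, AcOH (cat.), EtOH, 60 °C
Reagents that add atoms: 4-methylbenzenesulfonohydrazide, Cc1ccc(cc1)S(=O)(=O)NN
Why: Acid-catalysed condensation of the enone carbonyl with the sulfonyl hydrazide; conjugation keeps the C3=C4 alkene in place and C6 stays at its thermodynamic configuration.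

Step 10
Reactants: 17 N′-[(5S,6R)-6-(5,7-dimethoxy-2-oxo-2H-chromen-8-yl)-5-ethynyl-2,5-dimethylcyclohex-2-en-1-ylidene]-4-methylbenzenesulfonohydrazide
Product: 20 8-[(1R,6S)-6-ethynyl-3,6-dimethylcyclohex-2-en-1-yl]-5,7-dimethoxy-2H-chromen-2-one, via N-boryl hydrazide 18 (not isolated), via allylic diazene 19 (not isolated)
Conditions: catecholborane, CHCl3, 0 °C; NaOAc·3H2O, reflux
Reagents that add atoms: none
Why: Kabalka reduction: hydride adds to C5 of the C=N bond, acetate releases sulfinate to give the allylic diazene, and retro-ene loss of N2 delivers hydrogen to C3 and moves the alkene to C4=C5. No new stereocentre forms, and C6 is fixed from here on because it is no longer α to a C=X group.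

Step 11
Reactants: 20 8-[(1R,6S)-6-ethynyl-3,6-dimethylcyclohex-2-en-1-yl]-5,7-dimethoxy-2H-chromen-2-one
Product: 21 5,7-dimethoxy-8-[(1R,6R)-3,6-dimethyl-6-[(E)-2-(4,4,5,5-tetramethyl-1,3,2-dioxaborolan-2-yl)ethenyl]cyclohex-2-en-1-yl]-2H-chromen-2-one
Conditions: pinacolborane, Cp2Zr(H)Cl (10 mol%), Et3N (10 mol%), CH2Cl2, 40 °C
Reagents that add atoms: pinacolborane, CC1(C)OBOC1(C)C
Why: Zirconium-catalysed syn hydroboration of the terminal alkyne puts boron on the terminal carbon and gives the (E)-alkenylboronate; the trisubstituted ring alkene, the coumarin C3=C4 bond and the lactone should not react with pinacolborane under these conditions.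

Step 12
Reactants: 21 5,7-dimethoxy-8-[(1R,6R)-3,6-dimethyl-6-[(E)-2-(4,4,5,5-tetramethyl-1,3,2-dioxaborolan-2-yl)ethenyl]cyclohex-2-en-1-yl]-2H-chromen-2-one; 12 8-bromo-5,7-dimethoxy-2H-chromen-2-one
Product: 22 8-[(E)-2-[(1R,2R)-2-(5,7-dimethoxy-2-oxo-2H-chromen-8-yl)-1,4-dimethylcyclohex-3-en-1-yl]ethenyl]-5,7-dimethoxy-2H-chromen-2-one
Conditions: Pd(OAc)2 (5 mol%), SPhos (10 mol%), K3PO4, THF/H2O, 60 °C; dilute acid work-up
Reagents that add atoms: none
Why: Suzuki–Miyaura coupling with retention of alkene geometry; the dialkylbiarylphosphine allows oxidative addition and reductive elimination at the di-ortho-substituted bromide, and phosphate is mild enough for the lactones (any ring-opened carboxylate recloses on acidic work-up).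

## Compound list

1 | 2-methylbut-1-en-3-yne | C=C(C)C#C | starting material
2 | triisopropyl(3-methylbut-3-en-1-yn-1-yl)silane | C=C(C)C#C[Si](C(C)C)(C(C)C)C(C)C | intermediate
3 | trichloroacetyl chloride | ClC(=O)C(Cl)(Cl)Cl | starting material
4 | dichloroketene | ClC(Cl)=C=O | intermediate
5 | racemic 2,2-dichloro-3-methyl-3-[(triisopropylsilyl)ethynyl]cyclobutan-1-one | CC1(C#C[Si](C(C)C)(C(C)C)C(C)C)CC(=O)C1(Cl)Cl | intermediate
6 | 3-methyl-3-[(triisopropylsilyl)ethynyl]cyclobutan-1-one | CC1(C#C[Si](C(C)C)(C(C)C)C(C)C)CC(=O)C1 | intermediate
7 | prop-1-yn-1-ylmagnesium bromide | CC#C[Mg]Br | starting material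
8 | benzylchlorodimethylsilane | C[Si](C)(Cl)Cc1ccccc1 | starting material
9 | benzyldimethyl(prop-1-yn-1-yl)silane | CC#C[Si](C)(C)Cc1ccccc1 | intermediate
10 | (5R)-3-(benzyldimethylsilyl)-2,5-dimethyl-5-[(triisopropylsilyl)ethynyl]cyclohex-2-en-1-one | CC(C)[Si](C(C)C)(C(C)C)C#C[C@@]1(C)CC([Si](C)(C)Cc2ccccc2)=C(C)C(=O)C1 | intermediate
11 | 5,7-dimethoxy-2H-chromen-2-one (5,7-dimethoxycoumarin) | COc1cc(OC)c2ccc(=O)oc2c1 | starting material
12 | 8-bromo-5,7-dimethoxy-2H-chromen-2-one | COc1cc(OC)c2ccc(=O)oc2c1Br | intermediate
13 | lithium (5S)-3-(benzyldimethylsilyl)-2,5-dimethyl-5-[(triisopropylsilyl)ethynyl]cyclohexa-1(6),2-dien-1-olate (cross-conjugated C5–C6 enolate of 10, core numbering) | CC(C)[Si](C(C)C)(C(C)C)C#C[C@@]1(C)CC([Si](C)(C)Cc2ccccc2)=C(C)C(O[Li])=C1 | intermediate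
14 | chlorozinc (5S)-3-(benzyldimethylsilyl)-2,5-dimethyl-5-[(triisopropylsilyl)ethynyl]cyclohexa-1(6),2-dien-1-olate | CC(C)[Si](C(C)C)(C(C)C)C#C[C@@]1(C)CC([Si](C)(C)Cc2ccccc2)=C(C)C(O[Zn]Cl)=C1 | intermediate
15 | (5S,6R)-3-(benzyldimethylsilyl)-6-(5,7-dimethoxy-2-oxo-2H-chromen-8-yl)-2,5-dimethyl-5-[(triisopropylsilyl)ethynyl]cyclohex-2-en-1-one | CC(C)[Si](C(C)C)(C(C)C)C#C[C@@]1(C)CC([Si](C)(C)Cc2ccccc2)=C(C)C(=O)[C@H]1c1c(OC)cc(OC)c2ccc(=O)oc12 | intermediate
16 | (5S,6R)-6-(5,7-dimethoxy-2-oxo-2H-chromen-8-yl)-5-ethynyl-2,5-dimethylcyclohex-2-en-1-one | C#C[C@@]1(C)CC=C(C)C(=O)[C@H]1c1c(OC)cc(OC)c2ccc(=O)oc12 | intermediate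
17 | N′-[(5S,6R)-6-(5,7-dimethoxy-2-oxo-2H-chromen-8-yl)-5-ethynyl-2,5-dimethylcyclohex-2-en-1-ylidene]-4-methylbenzenesulfonohydrazide | C#C[C@@]1(C)CC=C(C)C(=NNS(=O)(=O)c2ccc(C)cc2)[C@H]1c1c(OC)cc(OC)c2ccc(=O)oc12 | intermediate
18 | N-(1,3,2-benzodioxaborol-2-yl)-N-[(5S,6R)-6-(5,7-dimethoxy-2-oxo-2H-chromen-8-yl)-5-ethynyl-2,5-dimethylcyclohex-2-en-1-yl]-N′-tosylhydrazine (C1 of the ring not defined) | C#C[C@@]1(C)CC=C(C)C(N(B2Oc3ccccc3O2)NS(=O)(=O)c2ccc(C)cc2)[C@H]1c1c(OC)cc(OC)c2ccc(=O)oc12 | intermediate
19 | 8-[(1R,6S)-2-diazenyl-6-ethynyl-3,6-dimethylcyclohex-3-en-1-yl]-5,7-dimethoxy-2H-chromen-2-one (allylic diazene, diazene carbon not defined) | C#C[C@@]1(C)CC=C(C)C(N=N)[C@H]1c1c(OC)cc(OC)c2ccc(=O)oc12 | intermediate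
20 | 8-[(1R,6S)-6-ethynyl-3,6-dimethylcyclohex-2-en-1-yl]-5,7-dimethoxy-2H-chromen-2-one | C#C[C@@]1(C)CCC(C)=C[C@H]1c1c(OC)cc(OC)c2ccc(=O)oc12 | intermediate
21 | 5,7-dimethoxy-8-[(1R,6R)-3,6-dimethyl-6-[(E)-2-(4,4,5,5-tetramethyl-1,3,2-dioxaborolan-2-yl)ethenyl]cyclohex-2-en-1-yl]-2H-chromen-2-one | CC1(C)OB(/C=C/[C@@]2(C)CCC(C)=C[C@H]2c2c(OC)cc(OC)c3ccc(=O)oc23)OC1(C)C | intermediate
22 | 8-[(E)-2-[(1R,2R)-2-(5,7-dimethoxy-2-oxo-2H-chromen-8-yl)-1,4-dimethylcyclohex-3-en-1-yl]ethenyl]-5,7-dimethoxy-2H-chromen-2-one | COc1cc(OC)c2ccc(=O)oc2c1/C=C/[C@@]1(C)CCC(C)=C[C@H]1c1c(OC)cc(OC)c2ccc(=O)oc12 | target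

## Step count and risks

Total step count: 12. Longest linear sequence: 10 steps (steps 1, 2, 3, 5, 7, 8, 9, 10, 11, 12 from compound 1); steps 4 and 6 are one-step branches.

Least certain steps:

**Step 5 (key step).** The most likely failure is poor discrimination between the two enantiotopic acyl C–C bonds in the β-carbon elimination, because the ligand must tell a methyl group from an alkynyl group on a carbon two bonds away from nickel. Leakage of alkyne regiochemistry and oligomerisation of 9 are secondary risks. Fallback (known chemistry): from 6 and 9 the established racemic insertion with Ni(cod)2 and PCy3 in toluene at 100 °C gives the racemic ketone F1. Its enantiomers are separated by preparative chromatography on a polysaccharide chiral stationary phase, and the (5R) enantiomer is 10, where the route is rejoined. The stereocentre then comes from resolution, not from catalyst control.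

**Step 7.** Transmetalation and reductive elimination may be too slow at an enolate carbon next to a quaternary centre with a di-ortho-substituted aryl partner. The enolate then has time to transfer a proton and react through the extended dienolate at C2, or the bromide is merely reduced. Fallback with reversed polarity: from 10, acylation of the enolate (LiN(SiMe3)2, 2,2,2-trifluoroethyl trifluoroacetate) gives trifluoroacetyl ketone F2. Detrifluoroacetylative diazo transfer (methanesulfonyl azide, Et3N, aqueous MeCN) gives α′-diazo enone F3. Decomposition with Rh2(OAc)4 in the presence of excess 11 lets the nucleophilic C8 of the arene attack the electrophilic carbenoid at C6 (formal aromatic C–H insertion; C1 has no hydrogen, so a 1,2-hydride shift cannot compete). Base equilibration at C6 then rejoins the route at 15.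

**Step 8.** The vinylic C–Si bond may cleave slowly or not at all while the alkyne is freed, because protonation at the silicon-bearing carbon is disfavoured on the electron-poor β-carbon of an enone. Fallback that removes the conjugation first: from 15, 1,2-reduction with NaBH4 and CeCl3·7H2O (MeOH, 0 °C) gives allylic alcohol F4, whose vinylsilane is now an ordinary electron-rich one. Bu4NF then removes both silyl groups to give alcohol F5, and MnO2 in CH2Cl2 reoxidises the allylic alcohol, rejoining the route at 16.

**Step 9 (with step 10).** Condensation may fail at a carbonyl group flanked by the C4 methyl group and by C6 with its bulky aryl group, or the hydrazide may add in conjugate fashion instead. Fallback that needs no carbonyl condensation: from 16, conjugate reduction with LiBH(s-Bu)3 (1 equiv, THF, −78 °C) and trapping of the regiodefined C4–C5 enolate with PhNTf2 gives enol triflate F6. Reduction of the triflate with Pd(OAc)2, PPh3, Bu3N and HCO2H in DMF at 60 °C leaves the alkene at C4=C5 and rejoins the route at 20, bypassing 17.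

## Further compounds

F1 | step 5 | racemic 3-(benzyldimethylsilyl)-2,5-dimethyl-5-[(triisopropylsilyl)ethynyl]cyclohex-2-en-1-one | CC(C)[Si](C(C)C)(C(C)C)C#CC1(C)CC([Si](C)(C)Cc2ccccc2)=C(C)C(=O)C1
F2 | step 7 | (5S)-3-(benzyldimethylsilyl)-2,5-dimethyl-6-(trifluoroacetyl)-5-[(triisopropylsilyl)ethynyl]cyclohex-2-en-1-one (C6 not defined) | CC(C)[Si](C(C)C)(C(C)C)C#C[C@@]1(C)CC([Si](C)(C)Cc2ccccc2)=C(C)C(=O)C1C(=O)C(F)(F)F
F3 | step 7 | (5R)-3-(benzyldimethylsilyl)-6-diazo-2,5-dimethyl-5-[(triisopropylsilyl)ethynyl]cyclohex-2-en-1-one | CC(C)[Si](C(C)C)(C(C)C)C#C[C@@]1(C)CC([Si](C)(C)Cc2ccccc2)=C(C)C(=O)C1=[N+]=[N-]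
F4 | step 8 | (5S,6R)-3-(benzyldimethylsilyl)-6-(5,7-dimethoxy-2-oxo-2H-chromen-8-yl)-2,5-dimethyl-5-[(triisopropylsilyl)ethynyl]cyclohex-2-en-1-ol (carbinol carbon not defined) | CC(C)[Si](C(C)C)(C(C)C)C#C[C@@]1(C)CC([Si](C)(C)Cc2ccccc2)=C(C)C(O)[C@H]1c1c(OC)cc(OC)c2ccc(=O)oc12
F5 | step 8 | (5S,6R)-6-(5,7-dimethoxy-2-oxo-2H-chromen-8-yl)-5-ethynyl-2,5-dimethylcyclohex-2-en-1-ol (carbinol carbon not defined) | C#C[C@@]1(C)CC=C(C)C(O)[C@H]1c1c(OC)cc(OC)c2ccc(=O)oc12
F6 | step 9 | (5S,6R)-6-(5,7-dimethoxy-2-oxo-2H-chromen-8-yl)-5-ethynyl-2,5-dimethylcyclohex-1-en-1-yl trifluoromethanesulfonate | C#C[C@@]1(C)CCC(C)=C(OS(=O)(=O)C(F)(F)F)[C@H]1c1c(OC)cc(OC)c2ccc(=O)oc12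
A1 | alternative 1 | bis(5-methoxyresorcinol mono(triisopropylsilyl) ether) on the (1R,6R) core, one ring at C6 and one on the (E)-ethenyl arm | COc1cc(O)c(c(O[Si](C(C)C)(C(C)C)C(C)C)c1)/C=C/[C@@]1(C)CCC(C)=C[C@H]1c1c(O)cc(OC)cc1O[Si](C(C)C)(C(C)C)C(C)C
A2 | alternative 1 | core bis(siloxyalkyne): (triisopropylsiloxy)ethynyl at C6 and (E)-4-(triisopropylsiloxy)but-1-en-3-ynyl at C1 | CC(C)[Si](C(C)C)(C(C)C)OC#C/C=C/[C@@]1(C)CCC(C)=C[C@H]1C#CO[Si](C(C)C)(C(C)C)C(C)C
A3 | alternative 1 | 3-methoxycyclobut-2-en-1-one | COC1=CC(=O)C1
A4 | alternative 2 | cis-fused Diels–Alder adduct with the allylsilane at C5 (C5 not defined) | COC(=O)[C@]12CC=C(C)C([Si](C)(C)C)[C@H]1c1c(OC2=O)cc(OC)c2ccc(=O)oc12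
A5 | alternative 2 | methyl 5-methoxy-2,8-dioxo-2H,8H-pyrano[2,3-f]chromene-9-carboxylate | COC(=O)C1=Cc2c(OC1=O)cc(OC)c1ccc(=O)oc21
A6 | alternative 2 | (E)-2-methyl-1-(trimethylsilyl)buta-1,3-diene | C=C/C(C)=C/[Si](C)(C)C
A7 | alternative 3 | (1S,2R)-2-(5,7-dihydroxy-2-oxo-2H-chromen-8-yl)-1,4-dimethylcyclohex-3-ene-1-carbonitrile | N#C[C@@]1(C)CCC(C)=C[C@H]1c1c(O)cc(O)c2ccc(=O)oc12
A8 | alternative 3 | methyl 6-[1-(6-cyano-3,6-dimethylcyclohex-2-en-1-yl)-2-oxopropyl]-2-oxo-2H-pyran-5-carboxylate, ring configured as in A7, side-chain CH not defined | N#C[C@@]1(C)CCC(C)=C[C@H]1C(C(C)=O)c1oc(=O)ccc1C(=O)OC
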